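Remark on the chemistry: the target is planar and achiral, so no configuration has to be set. The precursor and product structures of the key step map consistently onto the target (the benzofuran 4-methoxy group becomes the flavone 5-methoxy group, and the inserted carbon is C3), so no structure needed correcting. The 2-arylbenzofuranone stage is assumed to be too oxidation-prone to isolate and is therefore silylated in the flask in which it forms.

## Structural features

The target is a flavone: benzene ring A is fused to the 4-pyranone ring C (O1, C2, C3, C4, C4a, C8a), and benzene ring B is bonded through C1' to C2. Ring A is fully substituted, with a hydroxyl at C5 hydrogen-bonded to the C4 carbonyl and methoxy groups at C6, C7 and C8. Ring B is a methoxyhydroquinone with hydroxyls at C2' and C5' and a methoxy group at C4'. There is no stereocentre, so no stereocentres stand next to each other and nothing has to be controlled in that respect. The fragile parts are the hydroquinone of ring B, which oxidises to a quinone in air and faster under base; the pyranone, which hard nucleophiles open at C2; and the row of four oxygens on ring A, where a Lewis acid can remove more than one methyl group. The real difficulty is therefore the oxygen pattern, not the carbon skeleton: three free hydroxyls must be told apart from four methyl ethers, and ring C must be built on an electron-rich ring A that has only one open position. The C5 oxygen differs from the other ethers by its peri relation to the carbonyl, which allows its release by chelation at the very end. The key step exploits the fact that C3 is the only CH of ring C and sits between C2 and C4: a 2-aryl-3-silyloxybenzofuran already contains O1, C2, C4, C4a and C8a, so C3 can be inserted as a single carbene carbon into its C2=C(O) enol ether bond.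

## Logic of the disconnections

**19 back to 18.** The O–CH3 bond at C5 is restored. This oxygen is the only one peri to the C4 carbonyl, so it can travel as a methyl ether like its three neighbours and be freed last by chelation. The gain is that ring A of every earlier compound is a plain tetramethoxyarene derived from 1. The forward step must stop after the chelated ether and leave the methyl ethers at C6, C7, C8 and C4' alone.

**18 back to 17.** The C3–Br bond and the two O–benzyl bonds are restored. The bromine is the trace left by the dihalocarbene, and the benzyl groups mask the hydroquinone through the basic, palladium and carbene steps. All three are removable by one hydrogenolysis, which must not saturate C2=C3.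

**17 back to 14 and 15.** The bonds C2–C3 and C3–C4 are cut and C3 is removed as a one-carbon unit, so ring C contracts to a furan. This reduces the flavone to a benzofuran enol ether plus a C1 reagent. The forward step requires that the carbene attacks only the enol ether double bond and that the cyclopropane opens toward the six-membered ring.

**14 back to 8 and 11.** The C2–C1' bond and the O–Si bond are cut, which separates the two arenes completely. The forward step is a cross-coupling of a ketone enolate with a hindered, electron-rich aryl bromide. The resulting enolate must be trapped on oxygen before air reaches it.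

**8 back to 7, then to 4 and 5.** First the O1–C2 ether bond is cut, then the acyl–arene bond (C4–C4a in flavone numbering). Compound 4 has a single unsubstituted carbon, ortho to its hydroxyl, so the acylation has no regiochemical choice. The demand is C-acylation without loss of a methyl ether.

**4 back to 1.** The aryl C–O bond is cut. The two ring hydrogens of 1 are equivalent and each is ortho to a methoxy group, so metalation, borylation and oxidation can give only one phenol.

**11 back to 10, then to 9.** The C–Br bond is cut, then the two O–benzyl bonds. The forward bromination must go para to the methoxy group, which is the most activated and least hindered position of 10.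

## Other disconnections considered

**Alternative 1:** The cut is C4–C4a, made last on ring C.
- Forward step: the acid A1, (Z)-3-(2,5-diisopropoxy-4-methoxyphenyl)-3-(2,3,4,5-tetramethoxyphenoxy)prop-2-enoic acid, is activated with trifluoroacetic anhydride (or as its acid chloride with SnCl4). It acylates the one free carbon of its aryloxy ring to give A2, 2',5'-diisopropoxy-4',5,6,7,8-pentamethoxyflavone. A1 would come from phenol 4 and the propiolate A3, ethyl 3-(2,5-diisopropoxy-4-methoxyphenyl)prop-2-ynoate, by oxa-Michael addition and saponification.
- In favour: every reaction type is established, phenol 4 is shared with the chosen plan, and no halogen has to be removed. BCl3 should take off both isopropyl ethers and the chelated 5-methyl ether in one operation, so the endgame is one step shorter; on this point it is better than the chosen plan.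
- Against: only the Z acid can reach C4a. The E isomer places the acylium next to C6' of ring B and would close a five-membered ketone instead. The acylation site on ring A is flanked by the aryloxy oxygen and a methoxy group, whereas the competing position on ring B is less hindered. The enol ether linkage of A1 may also be cleaved by strong acid.
- Comparison: on mechanism this alternative is the more secure. On step economy it is about equal overall (roughly nine steps) and better after the key step. On structure the chosen plan is stronger, because its new carbon is bonded to C2 and C4 from the outset and no second electron-rich ring can compete for it.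

**Alternative 2:** The cut runs through ring B at C1'–C2' and C5'–C6'.
- Forward step: a Diels–Alder reaction of A4, 2-ethynyl-5,6,7,8-tetramethoxychromone, with the diene A5, 4-methoxy-2-(trimethylsilyloxy)furan. Opening of the oxygen bridge and aromatisation would give A6, 2',5'-dihydroxy-4',5,6,7,8-pentamethoxyflavone, which is the same compound as 18.
- In favour: ring B arrives with its three oxygens in place and both phenols free, so benzylation, bromination and hydrogenolysis all disappear; on protecting-group economy it is better than the chosen plan. The polarity is matched, since the nucleophilic C5 of A5 meets the electrophilic alkyne terminus of A4. It converges on 18, so the last step is shared and equal.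
- Against: A4 would need about five operations from 4 (C-acetylation, condensation and ring closure with an oxalate, partial reduction, alkyne homologation). Its alkyne is conjugated to a vinylogous ester, not a ketone, so it is only a moderate dienophile. Silyloxyfurans tend to react with such acceptors stepwise, in a vinylogous Mukaiyama–Michael manner that can stop before a benzene ring is formed. The C2=C3 bond of the chromone is a second acceptor, and the free hydroquinone is exposed to a hot reaction mixture.
- Comparison: on structure it matches the ring B pattern elegantly and is equal or better. On mechanism both key steps are untested on their substrates, and the chosen one has the closer analogies. On step economy the totals would be similar (about eight or nine), because the synthesis of A4 uses up what the free phenols save.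

**Alternative 3:** Ring A is cut at C5–C4a and, one stage earlier, at C8–C8a, leaving a pyranone and a four-carbon squarate unit.
- Forward step: the bromide A10, 2-[2,5-bis(benzyloxy)-4-methoxyphenyl]-6-bromo-4H-pyran-4-one, is metalated by halogen–magnesium exchange and added to A9, dimethyl squarate. O-Methylation of the adduct gives A7, 4-{6-[2,5-bis(benzyloxy)-4-methoxyphenyl]-4-oxo-4H-pyran-2-yl}-2,3,4-trimethoxycyclobut-2-en-1-one. Heating opens the four-membered ring, and the carbon that was the cyclobutenone carbonyl bonds to the adjacent pyranone CH in a six-electron closure. Tautomerisation gives A8, 2',5'-bis(benzyloxy)-5-hydroxy-4',6,7,8-tetramethoxyflavone.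
- In favour: the 5-hydroxyl is formed free and distinct from the three methoxy groups, so no selective demethylation is needed; on this point it is better than the chosen plan. The endgame is a single hydrogenolysis, one step shorter.
- Against: a carbanion at C6 of a 4-pyranone is hard to generate and keep, because the ring is itself an electrophile toward organometallics. A10 is not a trivial compound. Closure onto an electron-poor pyranone double bond has less precedent than closure onto arenes or simple alkenes. The whole route would run to about eleven steps.
- Comparison: on structure it solves the oxygen pattern of ring A most cleanly (better). On mechanism its thermal step is a known reaction type but its metalation step is doubtful, which is roughly equal in risk to the chosen key step. On step economy the chosen plan is shorter before the key step and longer by one step after it.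

Key step: step 7

## Route

Step 1
Reactants: 1 1,2,3,4-tetramethoxybenzene
Product: 4 2,3,4,5-tetramethoxyphenol, via aryllithium 2 (not isolated), via lithium aryltrimethoxyborate 3 (not isolated)
Conditions: n-BuLi, TMEDA, THF, 0 °C; B(OMe)3, −78 °C to rt; 30% H2O2, AcOH, 0 °C
Reagents that add atoms: hydrogen peroxide, OO (the phenol oxygen of 4); n-butyllithium, [Li]CCCC, and trimethyl borate, COB(OC)OC, leave atoms only in the transient 2 and 3
Why: Directed ortho-metalation; the two ring hydrogens of 1 are equivalent and each is ortho to a methoxy group, so one aryllithium forms, and borylation followed by peroxide-induced 1,2-shift of the aryl group from boron to oxygen should give the phenol.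

Step 2
Reactants: 4 2,3,4,5-tetramethoxyphenol; 5 chloroacetyl chloride
Product: 7 2-chloro-1-(2-hydroxy-3,4,5,6-tetramethoxyphenyl)ethan-1-one, via aryl chloroacetate 6 (not isolated)
Conditions: BF3·OEt2, (CH2Cl)2, 0 to 70 °C; H2O
Reagents that add atoms: none
Why: O-acylation followed by a BF3-promoted Fries rearrangement (Friedel–Crafts acylation); the only unsubstituted carbon of 4 is ortho to the hydroxyl, and BF3 is chosen over AlCl3 because it rarely cleaves aryl methyl ethers.

Step 3
Reactants: 7 2-chloro-1-(2-hydroxy-3,4,5,6-tetramethoxyphenyl)ethan-1-one
Product: 8 4,5,6,7-tetramethoxybenzofuran-3(2H)-one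
Conditions: NaOAc, EtOH, reflux
Reagents that add atoms: none
Why: Intramolecular Williamson etherification (5-exo-tet) of the phenoxide on the alpha-chloroketone; the weak base should close the ring without aldol self-condensation of the product.

Step 4
Reactants: 9 2-methoxyhydroquinone
Product: 10 1,4-bis(benzyloxy)-2-methoxybenzene
Conditions: BnBr, K2CO3, DMF, 60 °C, N2
Reagents that add atoms: benzyl bromide, BrCc1ccccc1
Why: Double Williamson ether synthesis; the inert atmosphere keeps the hydroquinone dianion from oxidising before both oxygens are alkylated.

Step 5
Reactants: 10 1,4-bis(benzyloxy)-2-methoxybenzene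
Product: 11 1-bromo-2,5-bis(benzyloxy)-4-methoxybenzene
Conditions: NBS, MeCN, 0 °C to rt
Reagents that add atoms: N-bromosuccinimide, O=C1CCC(=O)N1Br
Why: Electrophilic aromatic bromination; the carbon para to the methoxy group and ortho to one benzyloxy group is the most activated and least hindered, as in other 1,2,4-trialkoxybenzenes, while the carbon between two alkoxy groups is shielded.

Step 6
Reactants: 8 4,5,6,7-tetramethoxybenzofuran-3(2H)-one; 11 1-bromo-2,5-bis(benzyloxy)-4-methoxybenzene
Product: 14 {2-[2,5-bis(benzyloxy)-4-methoxyphenyl]-4,5,6,7-tetramethoxybenzofuran-3-yl}oxy(tert-butyl)dimethylsilane, via 2-arylbenzofuranone 12 (not isolated), via sodium enolate 13 (not isolated)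
Conditions: Pd(OAc)2 (cat.), XPhos, NaOtBu, toluene, 80 °C; then TBSOTf, 0 °C
Reagents that add atoms: tert-butyldimethylsilyl trifluoromethanesulfonate, CC(C)(C)[Si](C)(C)OS(=O)(=O)C(F)(F)F; sodium tert-butoxide, CC(C)(C)[O-].[Na+], leaves sodium only in the transient 13
Why: Palladium-catalysed ketone alpha-arylation (oxidative addition of 11 to zerovalent palladium, enolate binding, C–C reductive elimination promoted by the bulky biarylphosphine); the second equivalent of base holds the more acidic product as its aromatic benzofuran-3-olate, which resists a second arylation and is silylated on oxygen by the hard silyl triflate before it can autoxidise.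

Step 7
Reactants: 14 {2-[2,5-bis(benzyloxy)-4-methoxyphenyl]-4,5,6,7-tetramethoxybenzofuran-3-yl}oxy(tert-butyl)dimethylsilane; 15 bromoform
Product: 17 2',5'-bis(benzyloxy)-3-bromo-4',5,6,7,8-pentamethoxyflavone, via dibromocyclopropane 16 (not isolated)
Conditions: KOtBu, toluene, −20 °C to rt
Reagents that add atoms: none
Why: Proposed new method: tert-butoxide deprotonates 15 and the tribromomethyl anion loses bromide to give dibromocarbene, an electrophilic singlet carbene that should add in a concerted (2+1) cheletropic manner to the C2=C3 bond of 14, a tetrasubstituted enol ether activated by both the ring oxygen and the silyloxy group. The resulting 16 is a donor-substituted gem-dibromocyclopropane whose fused C–C bond should break in a disrotatory two-electron electrocyclic opening as the bromide syn to the five-membered ring departs, with the lone pairs of O1 and of the silyloxy oxygen stabilising both ends of the developing allyl cation. Transfer of the silyl group from oxygen to bromide then turns the old benzofuran C3 into the C4 carbonyl, so the inserted carbon ends as C3–Br between C2 and C4 and the furan has become the pyranone ring C. The closest known reaction types are the dihalocarbene ring expansion of cyclic silyl enol ethers to 2-halocycloalkenones and the halocarbene expansion of indoles and benzofurans (Ciamician–Dennstedt type), but their combination on a 2-aryl-3-silyloxybenzofuran has no direct precedent. Ring C is closed by one-carbon ring expansion and not by an end-on cyclisation, so the six-membered ring exists as soon as the shared cyclopropane bond opens and no other ring size can form. No stereocentre is created in 17, and the two transient stereocentres of 16 are cis by necessity and vanish on opening. The selectivity needed is chemoselectivity for the enol ether over the alkoxyarene rings and the benzylic C–H bonds, which the much higher nucleophilicity of the doubly oxygenated alkene should secure; regiochemistry is not in question because the carbene carbon is bonded to C2 and to the future C4 from the start.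

Step 8
Reactants: 17 2',5'-bis(benzyloxy)-3-bromo-4',5,6,7,8-pentamethoxyflavone
Product: 18 2',5'-dihydroxy-4',5,6,7,8-pentamethoxyflavone
Conditions: H2 (1 atm), 10% Pd/C, NaOAc, EtOAc–MeOH, rt
Reagents that add atoms: none
Why: Heterogeneous hydrogenolysis of the C3–Br bond and of both benzylic C–O bonds in one operation; NaOAc takes up the HBr, and the C2=C3 bond of a flavone is a vinylogous ester double bond that should be reduced far more slowly at atmospheric pressure.

Step 9
Reactants: 18 2',5'-dihydroxy-4',5,6,7,8-pentamethoxyflavone
Product: 19 2',5,5'-trihydroxy-4',6,7,8-tetramethoxyflavone (CNP0161877.0)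
Conditions: BCl3, CH2Cl2, −78 to 0 °C; H2O
Reagents that add atoms: none
Why: Chelation-controlled Lewis acid demethylation; boron bridges the C4 carbonyl and the peri 5-methoxy oxygen in a six-membered chelate, chloride removes that methyl group by SN2, and the non-chelated ethers should react much more slowly at low temperature, while the phenols of ring B are borylated only transiently and freed on hydrolysis.

## Compound list

1 | 1,2,3,4-tetramethoxybenzene | COc1ccc(OC)c(OC)c1OC | starting material
2 | (2,3,4,5-tetramethoxyphenyl)lithium | [Li]c1cc(OC)c(OC)c(OC)c1OC | intermediate (not isolated)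
3 | lithium trimethoxy(2,3,4,5-tetramethoxyphenyl)borate | [Li+].CO[B-](OC)(OC)c1cc(OC)c(OC)c(OC)c1OC | intermediate (not isolated)
4 | 2,3,4,5-tetramethoxyphenol | COc1cc(O)c(OC)c(OC)c1OC | intermediate
5 | chloroacetyl chloride | ClCC(Cl)=O | starting material
6 | 2,3,4,5-tetramethoxyphenyl 2-chloroacetate | COc1cc(OC(=O)CCl)c(OC)c(OC)c1OC | intermediate (not isolated)
7 | 2-chloro-1-(2-hydroxy-3,4,5,6-tetramethoxyphenyl)ethan-1-one | COc1c(OC)c(OC)c(C(=O)CCl)c(O)c1OC | intermediate
8 | 4,5,6,7-tetramethoxybenzofuran-3(2H)-one | COc1c(OC)c(OC)c2c(c1OC)OCC2=O | intermediate
9 | 2-methoxyhydroquinone | COc1cc(O)ccc1O | starting material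
10 | 1,4-bis(benzyloxy)-2-methoxybenzene | COc1cc(OCc2ccccc2)ccc1OCc1ccccc1 | intermediate
11 | 1-bromo-2,5-bis(benzyloxy)-4-methoxybenzene | COc1cc(OCc2ccccc2)c(Br)cc1OCc1ccccc1 | intermediate
12 | 2-[2,5-bis(benzyloxy)-4-methoxyphenyl]-4,5,6,7-tetramethoxybenzofuran-3(2H)-one (racemic; C2 epimerises through the enolate) | COc1cc(OCc2ccccc2)c(C2Oc3c(OC)c(OC)c(OC)c(OC)c3C2=O)cc1OCc1ccccc1 | intermediate (not isolated)
13 | sodium 2-[2,5-bis(benzyloxy)-4-methoxyphenyl]-4,5,6,7-tetramethoxybenzofuran-3-olate | [Na+].COc1cc(OCc2ccccc2)c(-c2oc3c(OC)c(OC)c(OC)c(OC)c3c2[O-])cc1OCc1ccccc1 | intermediate (not isolated)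
14 | {2-[2,5-bis(benzyloxy)-4-methoxyphenyl]-4,5,6,7-tetramethoxybenzofuran-3-yl}oxy(tert-butyl)dimethylsilane | COc1cc(OCc2ccccc2)c(-c2oc3c(OC)c(OC)c(OC)c(OC)c3c2O[Si](C)(C)C(C)(C)C)cc1OCc1ccccc1 | intermediate
15 | bromoform | BrC(Br)Br | starting material
16 | 1a-[2,5-bis(benzyloxy)-4-methoxyphenyl]-1,1-dibromo-6b-[(tert-butyldimethylsilyl)oxy]-3,4,5,6-tetramethoxy-1a,6b-dihydro-1H-cyclopropa[b]benzofuran (racemic, cis-fused; one enantiomer drawn) | COc1cc(OCc2ccccc2)c(cc1OCc1ccccc1)[C@]12Oc3c(OC)c(OC)c(OC)c(OC)c3[C@@]1(O[Si](C)(C)C(C)(C)C)C2(Br)Br | intermediate (not isolated)
17 | 2',5'-bis(benzyloxy)-3-bromo-4',5,6,7,8-pentamethoxyflavone | COc1cc(OCc2ccccc2)c(-c2oc3c(OC)c(OC)c(OC)c(OC)c3c(=O)c2Br)cc1OCc1ccccc1 | intermediate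
18 | 2',5'-dihydroxy-4',5,6,7,8-pentamethoxyflavone | COc1cc(O)c(-c2cc(=O)c3c(OC)c(OC)c(OC)c(OC)c3o2)cc1O | intermediate
19 | 2',5,5'-trihydroxy-4',6,7,8-tetramethoxyflavone (CNP0161877.0) | COc1cc(O)c(-c2cc(=O)c3c(O)c(OC)c(OC)c(OC)c3o2)cc1O | target

## Step count and risks

Total step count: 9. Longest linear sequence: 7 steps (steps 1, 2, 3, 6, 7, 8, 9); the ring B branch (steps 4 and 5) joins at step 6.

**Step 7 (key step).**
- What may go wrong: the carbene may be consumed by the base before it reaches the hindered tetrasubstituted double bond, which is flanked by the peri methoxy group and the ortho-benzyloxy aryl ring. The silyl group may be stripped by tert-butoxide before cyclopropanation. The cyclopropane may collapse by protonation to a C2-dibromomethyl ketone instead of expanding. The pyranone product may be opened at C2 by excess alkoxide.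
- Fallback (known chemistry, from 4 and 11, rejoining at 18): phenol 4 is C-acetylated with AcOH and BF3·OEt2 to 1-(2-hydroxy-3,4,5,6-tetramethoxyphenyl)ethan-1-one F1. Bromide 11 is converted by bromine–lithium exchange (n-BuLi, THF, −78 °C) and DMF into 2,5-bis(benzyloxy)-4-methoxybenzaldehyde F2. Claisen–Schmidt condensation of these two (KOH, EtOH) should give (E)-3-[2,5-bis(benzyloxy)-4-methoxyphenyl]-1-(2-hydroxy-3,4,5,6-tetramethoxyphenyl)prop-2-en-1-one F3. Oxidative cyclisation with catalytic I2 in hot DMSO should give 2',5'-bis(benzyloxy)-4',5,6,7,8-pentamethoxyflavone F4, and hydrogenolysis (H2, Pd/C) returns to the route at 18.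

**Step 6.**
- What may go wrong: aldol self-condensation of the benzofuranone enolate before coupling; slow reductive elimination from a stabilised, phenoxide-like enolate with an ortho-substituted electron-rich aryl group; O-arylation in place of C-arylation; autoxidation of the enolate if air enters before silylation.
- Fallback (reversed polarity, from 8 and 11, rejoining at 14): ketone 8 is brominated at C2 with CuBr2 (ring A has no free position) to 2-bromo-4,5,6,7-tetramethoxybenzofuran-3(2H)-one F5. This is silylated (TBSOTf, Et3N) to [(2-bromo-4,5,6,7-tetramethoxybenzofuran-3-yl)oxy](tert-butyl)dimethylsilane F6. Bromide 11 is converted by Miyaura borylation (bis(pinacolato)diboron, PdCl2(dppf), KOAc) into 2-[2,5-bis(benzyloxy)-4-methoxyphenyl]-4,4,5,5-tetramethyl-1,3,2-dioxaborolane F7. Anhydrous Suzuki–Miyaura coupling of F6 with F7 (Pd(OAc)2, SPhos, K3PO4, toluene) should give 14.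

**Step 2.**
- What may go wrong: the reaction may stop at the aryl ester if the Fries migration into the crowded position between the hydroxyl and a methoxy group is slow. Forcing it may cleave the methyl ether ortho to the new ketone.
- Fallback (ring closure by acylation instead of by etherification, from 4, rejoining at 8): phenol 4 is O-alkylated with chloroacetic acid and aqueous NaOH to 2-(2,3,4,5-tetramethoxyphenoxy)acetic acid F8. Intramolecular Friedel–Crafts acylation with P2O5–MeSO3H should close this directly to 8.

**Step 9.**
- What may go wrong: demethylation beyond C5, either at C6 once boron is held at the 5-oxygen, or at C4' through a five-membered boron bridge from the neighbouring 5'-oxygen. The free hydroquinone may also oxidise during work-up.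
- Fallback (demethylation while ring B is still protected, from 17, rejoining at 19): 17 is treated with MgI2·OEt2 in warm toluene–THF, a chelation-dependent reagent too weak to touch non-chelated benzyl or methyl ethers, to give 2',5'-bis(benzyloxy)-3-bromo-5-hydroxy-4',6,7,8-tetramethoxyflavone F9. The hydrogenolysis conditions of step 8 (H2, Pd/C, NaOAc) should then give 19 directly, so the final operation is a neutral filtration and not a Lewis acid quench.

## Further compounds

F1 | step 7 | 1-(2-hydroxy-3,4,5,6-tetramethoxyphenyl)ethan-1-one | COc1c(OC)c(OC)c(C(C)=O)c(O)c1OC
F2 | step 7 | 2,5-bis(benzyloxy)-4-methoxybenzaldehyde | COc1cc(OCc2ccccc2)c(C=O)cc1OCc1ccccc1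
F3 | step 7 | (E)-3-[2,5-bis(benzyloxy)-4-methoxyphenyl]-1-(2-hydroxy-3,4,5,6-tetramethoxyphenyl)prop-2-en-1-one | COc1cc(OCc2ccccc2)c(/C=C/C(=O)c2c(O)c(OC)c(OC)c(OC)c2OC)cc1OCc1ccccc1
F4 | step 7 | 2',5'-bis(benzyloxy)-4',5,6,7,8-pentamethoxyflavone | COc1cc(OCc2ccccc2)c(-c2cc(=O)c3c(OC)c(OC)c(OC)c(OC)c3o2)cc1OCc1ccccc1
F5 | step 6 | 2-bromo-4,5,6,7-tetramethoxybenzofuran-3(2H)-one (racemic) | COc1c(OC)c(OC)c2c(c1OC)OC(Br)C2=O
F6 | step 6 | [(2-bromo-4,5,6,7-tetramethoxybenzofuran-3-yl)oxy](tert-butyl)dimethylsilane | COc1c(OC)c(OC)c2c(c1OC)oc(Br)c2O[Si](C)(C)C(C)(C)C
F7 | step 6 | 2-[2,5-bis(benzyloxy)-4-methoxyphenyl]-4,4,5,5-tetramethyl-1,3,2-dioxaborolane | COc1cc(OCc2ccccc2)c(B2OC(C)(C)C(C)(C)O2)cc1OCc1ccccc1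
F8 | step 2 | 2-(2,3,4,5-tetramethoxyphenoxy)acetic acid | COc1cc(OCC(=O)O)c(OC)c(OC)c1OC
F9 | step 9 | 2',5'-bis(benzyloxy)-3-bromo-5-hydroxy-4',6,7,8-tetramethoxyflavone | COc1cc(OCc2ccccc2)c(-c2oc3c(OC)c(OC)c(OC)c(O)c3c(=O)c2Br)cc1OCc1ccccc1
A1 | alternative 1 | (Z)-3-(2,5-diisopropoxy-4-methoxyphenyl)-3-(2,3,4,5-tetramethoxyphenoxy)prop-2-enoic acid | OC(=O)/C=C(\Oc1cc(OC)c(OC)c(OC)c1OC)c1cc(OC(C)C)c(OC)cc1OC(C)C
A2 | alternative 1 | 2',5'-diisopropoxy-4',5,6,7,8-pentamethoxyflavone | COc1cc(OC(C)C)c(-c2cc(=O)c3c(OC)c(OC)c(OC)c(OC)c3o2)cc1OC(C)C
A3 | alternative 1 | ethyl 3-(2,5-diisopropoxy-4-methoxyphenyl)prop-2-ynoate | CCOC(=O)C#Cc1cc(OC(C)C)c(OC)cc1OC(C)C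
A4 | alternative 2 | 2-ethynyl-5,6,7,8-tetramethoxychromone | C#Cc1cc(=O)c2c(OC)c(OC)c(OC)c(OC)c2o1
A5 | alternative 2 | 4-methoxy-2-(trimethylsilyloxy)furan | COc1coc(O[Si](C)(C)C)c1
A6 | alternative 2 | 2',5'-dihydroxy-4',5,6,7,8-pentamethoxyflavone | COc1cc(O)c(-c2cc(=O)c3c(OC)c(OC)c(OC)c(OC)c3o2)cc1O
A7 | alternative 3 | 4-{6-[2,5-bis(benzyloxy)-4-methoxyphenyl]-4-oxo-4H-pyran-2-yl}-2,3,4-trimethoxycyclobut-2-en-1-one (racemic) | COC1=C(OC)C(OC)(c2cc(=O)cc(-c3cc(OCc4ccccc4)c(OC)cc3OCc3ccccc3)o2)C1=O
A8 | alternative 3 | 2',5'-bis(benzyloxy)-5-hydroxy-4',6,7,8-tetramethoxyflavone | COc1cc(OCc2ccccc2)c(-c2cc(=O)c3c(O)c(OC)c(OC)c(OC)c3o2)cc1OCc1ccccc1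
A9 | alternative 3 | dimethyl squarate | COC1=C(OC)C(=O)C1=O
A10 | alternative 3 | 2-[2,5-bis(benzyloxy)-4-methoxyphenyl]-6-bromo-4H-pyran-4-one | COc1cc(OCc2ccccc2)c(-c2cc(=O)cc(Br)o2)cc1OCc1ccccc1
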